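**Strategy.** The cyclohexene ring is cut at two σ-bonds, ring CH2–C(quaternary) and C(methyl)(sp2)–CH(CH2OAr), into a 2-silyloxypenta-1,3-diene and a (Z)-β,β-disubstituted enal. A catalytic enantioselective Diels–Alder reaction joins them in one operation and sets the quaternary carbon and its CH neighbour. The cis relation of the aryloxymethyl and propanoate arms on these two ring atoms is simply the Z geometry of the enal, and the diene's 2-oxygen and 4-methyl groups both steer the regiochemistry. The enol ether left on the C(Me)=CH–CH(isopropenyl)–CH2 arc is then oxidised to an enone, reduced under catalyst control and replaced by isopropenyl with inversion through a π-allyl coupling.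

Key step: step 5

Assumption: the epimer of 9, 10 and 12 at the methyl-bearing ring carbon (exo adduct) need not be removed, because this centre becomes sp2 in step 8; the endo isomer is drawn.
Assumption: the oxazaborolidinium ion in step 5 is taken to be whichever enantiomer gives 9; one calibration run settles the choice.

Step 1
Reactants: 1 but-2-yn-1-ol
Product: 3 (Z)-3-iodobut-2-en-1-ol, via cyclic alkenylaluminate 2 (not isolated)
Conditions: NaAlH2(OCH2CH2OMe)2, Et2O, 0 → 23 °C; then iodine, THF, −78 °C
Reagents that add atoms: iodine, [I][I]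
Why: The alkoxide-bound aluminium hydride adds trans across the alkyne with aluminium on the distal carbon (five-membered aluminate 2), and iodinolysis of the C–Al bond with retention should give the Z iodide with iodine cis to CH2OH (trans-hydroalumination–iodination of a propargylic alcohol).

Step 2
Reactants: 3 (Z)-3-iodobut-2-en-1-ol; 4 (3-ethoxy-3-oxopropyl)zinc bromide
Product: 5 ethyl (Z)-6-hydroxy-4-methylhex-4-enoate
Conditions: Pd(PPh3)4 (5 mol %), 4 (2.5 equiv), THF, 23 → 50 °C
Reagents that add atoms: none
Why: Negishi sp2–sp3 coupling of the zinc homoenolate with the vinyl iodide proceeds with retention of alkene geometry, so the ester chain takes the place of iodine cis to CH2OH; the organozinc tolerates the ester and is only slowly protonated by the free alcohol, hence the excess.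

Step 3
Reactants: 5 ethyl (Z)-6-hydroxy-4-methylhex-4-enoate
Product: 6 ethyl (Z)-4-methyl-6-oxohex-4-enoate
Conditions: MnO2, CH2Cl2, 0 → 23 °C; filter and use at once
Reagents that add atoms: none
Why: MnO2 oxidises the allylic alcohol to the enal under neutral heterogeneous conditions that should leave the Z geometry and the ester untouched (allylic oxidation); immediate use limits Z to E drift.

Step 4
Reactants: 7 (E)-pent-3-en-2-one
Product: 8 (E)-2-(tert-butyldimethylsilyloxy)penta-1,3-diene
Conditions: TBSOTf, Et3N, CH2Cl2, 0 °C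
Reagents that add atoms: tert-butyldimethylsilyl trifluoromethanesulfonate, CC(C)(C)[Si](C)(C)OS(=O)(=O)C(F)(F)F
Why: Soft enolisation of the methyl ketone silylates oxygen on the CH3 side and gives the cross-conjugated 2-silyloxydiene with the E-propenyl unit intact (silyl dienol ether formation).

Step 5
Reactants: 6 ethyl (Z)-4-methyl-6-oxohex-4-enoate; 8 (E)-2-(tert-butyldimethylsilyloxy)penta-1,3-diene
Product: 9 ethyl 3-[(1R,5S,6S)-3-(tert-butyldimethylsilyloxy)-6-formyl-1,5-dimethylcyclohex-3-en-1-yl]propanoate (formyl cis to the propanoate chain and to the 5-methyl, trans to the 1-methyl)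
Conditions: 3,3-diphenyl-1-(2-methylphenyl)tetrahydro-1H,3H-pyrrolo[1,2-c][1,3,2]oxazaborole (20 mol %, a single enantiomer chosen to give 9) activated with HNTf2 (20 mol %), 8 (3 equiv), CH2Cl2, −78 → −40 °C; Et3N quench
Reagents that add atoms: none
Why: The chiral oxazaborolidinium ion binds the formyl oxygen of s-trans enal 6 and lowers its LUMO, and diene 8 adds in a concerted, asynchronous normal-demand Diels–Alder reaction whose leading bond runs from the unhindered CH2 terminus of the diene to the β,β-disubstituted carbon. The closest known reaction type is the oxazaborolidinium-catalysed enantioselective Diels–Alder reaction of α,β-unsaturated aldehydes with 2-silyloxy-1,3-dienes, together with Lewis-acid Diels–Alder reactions of β,β-disubstituted enals and enones that create quaternary carbons. The cyclohexene ring closes by intermolecular suprafacial [4+2] cycloaddition, both new σ-bonds forming on one face of each partner. The quaternary carbon and the adjacent formyl-bearing carbon take their relative configuration from the Z geometry of 6 (formyl and ester chain stay cis) and their absolute configuration from the catalyst, which covers one enal face so that the diene adds to the si face of the α-carbon; the methyl-bearing carbon is set by endo approach but is erased in step 8. Regiochemistry needs the silyloxy group para and the diene methyl ortho to the formyl-bearing carbon, and both donor groups of 8 reinforce this. Chemoselectivity over 1,2-addition (Mukaiyama aldol) and over Z to E isomerisation of 6 is to be secured by the low temperature, the bulky silyl enol ether and the non-nucleophilic triflimide counter-ion.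

Step 6
Reactants: 9 ethyl 3-[(1R,5S,6S)-3-(tert-butyldimethylsilyloxy)-6-formyl-1,5-dimethylcyclohex-3-en-1-yl]propanoate
Product: 10 ethyl 3-[(1R,5R,6S)-3-(tert-butyldimethylsilyloxy)-6-(hydroxymethyl)-1,5-dimethylcyclohex-3-en-1-yl]propanoate
Conditions: NaBH4, EtOH, 0 °C
Reagents that add atoms: none
Why: NaBH4 reduces the hindered aldehyde to the primary alcohol faster than its α-centre can epimerise; the silyl enol ether and the ethyl ester (matched solvent ethanol) should survive (hydride reduction).

Step 7
Reactants: 10 ethyl 3-[(1R,5R,6S)-3-(tert-butyldimethylsilyloxy)-6-(hydroxymethyl)-1,5-dimethylcyclohex-3-en-1-yl]propanoate; 11 umbelliferone (7-hydroxy-2H-chromen-2-one)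
Product: 12 ethyl 3-[(1R,5R,6S)-3-(tert-butyldimethylsilyloxy)-1,5-dimethyl-6-{[(2-oxo-2H-chromen-7-yl)oxy]methyl}cyclohex-3-en-1-yl]propanoate
Conditions: PPh3, DIAD, THF, 0 → 23 °C
Reagents that add atoms: none
Why: Mitsunobu etherification: the primary alcohol is activated as its oxyphosphonium ion and displaced at CH2 by the acidic phenol (pKa about 8), no stereocentre being involved, under neutral conditions that the silyl enol ether should tolerate.

Step 8
Reactants: 12 ethyl 3-[(1R,5R,6S)-3-(tert-butyldimethylsilyloxy)-1,5-dimethyl-6-{[(2-oxo-2H-chromen-7-yl)oxy]methyl}cyclohex-3-en-1-yl]propanoate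
Product: 13 ethyl 3-[(1R,2R)-1,3-dimethyl-5-oxo-2-{[(2-oxo-2H-chromen-7-yl)oxy]methyl}cyclohex-3-en-1-yl]propanoate
Conditions: Pd(OAc)2 (1.1 equiv), MeCN, 23 °C
Reagents that add atoms: none
Why: Saegusa–Ito oxidation: Pd(OAc)2 turns the regiodefined silyl enol ether into a palladium enolate whose only β-hydrogen sits on the methyl-bearing carbon, so β-hydride elimination gives the 3-methyl enone, erases the unneeded stereocentre (both epimers converge) and, being near neutral, should avoid vinylogous loss of the aryloxide.

Step 9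
Reactants: 13 ethyl 3-[(1R,2R)-1,3-dimethyl-5-oxo-2-{[(2-oxo-2H-chromen-7-yl)oxy]methyl}cyclohex-3-en-1-yl]propanoate
Product: 14 ethyl 3-[(1R,2R,5R)-5-hydroxy-1,3-dimethyl-2-{[(2-oxo-2H-chromen-7-yl)oxy]methyl}cyclohex-3-en-1-yl]propanoate (hydroxyl trans to both side arms, cis to the 1-methyl)
Conditions: (S)-1-methyl-3,3-diphenyltetrahydro-1H,3H-pyrrolo[1,2-c][1,3,2]oxazaborole (20 mol %), catecholborane, toluene, −78 °C; aqueous work-up
Reagents that add atoms: none
Why: CBS reduction: with the alkenyl side as the large group the catalyst delivers hydride to the carbonyl face cis to the two side arms, giving the (5R)-alcohol; the substrate's own bias (the axial methyl on the quaternary carbon screens the other face) is matched, and clean 1,2-reduction spares the coumarin and the ester.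

Step 10
Reactants: 14 ethyl 3-[(1R,2R,5R)-5-hydroxy-1,3-dimethyl-2-{[(2-oxo-2H-chromen-7-yl)oxy]methyl}cyclohex-3-en-1-yl]propanoate
Product: 15 ethyl 3-[(1R,2R,5R)-5-[(methoxycarbonyl)oxy]-1,3-dimethyl-2-{[(2-oxo-2H-chromen-7-yl)oxy]methyl}cyclohex-3-en-1-yl]propanoate
Conditions: ClCO2Me, pyridine, 4-(dimethylamino)pyridine (cat.), CH2Cl2, 0 °C
Reagents that add atoms: methyl chloroformate, COC(=O)Cl
Why: O-acylation of the secondary allylic alcohol with retention gives the methyl carbonate, a leaving group for zerovalent palladium that releases its own base (carbonate formation).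

Step 11
Reactants: 15 ethyl 3-[(1R,2R,5R)-5-[(methoxycarbonyl)oxy]-1,3-dimethyl-2-{[(2-oxo-2H-chromen-7-yl)oxy]methyl}cyclohex-3-en-1-yl]propanoate; 16 isopropenylboronic acid pinacol ester (4,4,5,5-tetramethyl-2-(prop-1-en-2-yl)-1,3,2-dioxaborolane)
Product: 17 ethyl 3-[(1R,2R,5S)-1,3-dimethyl-2-{[(2-oxo-2H-chromen-7-yl)oxy]methyl}-5-(prop-1-en-2-yl)cyclohex-3-en-1-yl]propanoate
Conditions: Pd(PPh3)4 (5 mol %), 16 (2 equiv), THF, 60 °C, no added base
Reagents that add atoms: none
Why: Suzuki–Miyaura-type allyl–alkenyl coupling: zerovalent palladium ionises the carbonate anti to a π-allyl complex, the liberated methoxide activates the boronate, and reductive elimination delivers isopropenyl from the palladium face to the less substituted allyl terminus, so net inversion should place isopropenyl cis to both side arms and leave the trisubstituted alkene in place.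

Step 12
Reactants: 17 ethyl 3-[(1R,2R,5S)-1,3-dimethyl-2-{[(2-oxo-2H-chromen-7-yl)oxy]methyl}-5-(prop-1-en-2-yl)cyclohex-3-en-1-yl]propanoate
Product: 19 3-[(1R,2R,5S)-1,3-dimethyl-2-{[(2-oxo-2H-chromen-7-yl)oxy]methyl}-5-(prop-1-en-2-yl)cyclohex-3-en-1-yl]propanoic acid (CNP0301632.1), via ring-opened trilithium salt 18 (not isolated)
Conditions: LiOH (4 equiv), THF/H2O, 23 °C, dark; then 1 M HCl to pH 2
Reagents that add atoms: lithium hydroxide, [Li+].[OH-]
Why: Saponification of the ethyl ester; the coumarin lactone opens to the Z-configured phenoxide–acrylate 18 and should reclose spontaneously on acidification, while the skipped diene and all stereocentres are inert to these conditions.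

Compound list
1 | but-2-yn-1-ol | CC#CCO | starting material
2 | sodium cyclic alkenylaluminate (five-membered O–CH2–CH=C(CH3)–Al ring, aluminium carrying two 2-methoxyethoxy groups) | [Na+].CC1=CCO[Al-]1(OCCOC)OCCOC | intermediate (not isolated)
3 | (Z)-3-iodobut-2-en-1-ol | C/C(I)=C/CO | intermediate
4 | (3-ethoxy-3-oxopropyl)zinc bromide | CCOC(=O)CC[Zn]Br | starting material
5 | ethyl (Z)-6-hydroxy-4-methylhex-4-enoate | CCOC(=O)CC/C(C)=C\CO | intermediate
6 | ethyl (Z)-4-methyl-6-oxohex-4-enoate | CCOC(=O)CC/C(C)=C\C=O | intermediate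
7 | (E)-pent-3-en-2-one | C/C=C/C(C)=O | starting material
8 | (E)-2-(tert-butyldimethylsilyloxy)penta-1,3-diene | C=C(O[Si](C)(C)C(C)(C)C)/C=C/C | intermediate
9 | ethyl 3-[(1R,5S,6S)-3-(tert-butyldimethylsilyloxy)-6-formyl-1,5-dimethylcyclohex-3-en-1-yl]propanoate | CC(C)(C)[Si](C)(C)OC1=C[C@H](C)[C@H](C=O)[C@](C)(CCC(=O)OCC)C1 | intermediate
10 | ethyl 3-[(1R,5R,6S)-3-(tert-butyldimethylsilyloxy)-6-(hydroxymethyl)-1,5-dimethylcyclohex-3-en-1-yl]propanoate | CC(C)(C)[Si](C)(C)OC1=C[C@H](C)[C@H](CO)[C@](C)(CCC(=O)OCC)C1 | intermediate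
11 | umbelliferone (7-hydroxy-2H-chromen-2-one) | Oc1ccc2ccc(=O)oc2c1 | starting material
12 | ethyl 3-[(1R,5R,6S)-3-(tert-butyldimethylsilyloxy)-1,5-dimethyl-6-{[(2-oxo-2H-chromen-7-yl)oxy]methyl}cyclohex-3-en-1-yl]propanoate | CC(C)(C)[Si](C)(C)OC1=C[C@H](C)[C@H](COc2ccc3ccc(=O)oc3c2)[C@](C)(CCC(=O)OCC)C1 | intermediate
13 | ethyl 3-[(1R,2R)-1,3-dimethyl-5-oxo-2-{[(2-oxo-2H-chromen-7-yl)oxy]methyl}cyclohex-3-en-1-yl]propanoate | O=C1C=C(C)[C@H](COc2ccc3ccc(=O)oc3c2)[C@](C)(CCC(=O)OCC)C1 | intermediate
14 | ethyl 3-[(1R,2R,5R)-5-hydroxy-1,3-dimethyl-2-{[(2-oxo-2H-chromen-7-yl)oxy]methyl}cyclohex-3-en-1-yl]propanoate | O[C@H]1C=C(C)[C@H](COc2ccc3ccc(=O)oc3c2)[C@](C)(CCC(=O)OCC)C1 | intermediate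
15 | ethyl 3-[(1R,2R,5R)-5-[(methoxycarbonyl)oxy]-1,3-dimethyl-2-{[(2-oxo-2H-chromen-7-yl)oxy]methyl}cyclohex-3-en-1-yl]propanoate | COC(=O)O[C@H]1C=C(C)[C@H](COc2ccc3ccc(=O)oc3c2)[C@](C)(CCC(=O)OCC)C1 | intermediate
16 | isopropenylboronic acid pinacol ester | C=C(C)B1OC(C)(C)C(C)(C)O1 | starting material
17 | ethyl 3-[(1R,2R,5S)-1,3-dimethyl-2-{[(2-oxo-2H-chromen-7-yl)oxy]methyl}-5-(prop-1-en-2-yl)cyclohex-3-en-1-yl]propanoate | C=C(C)[C@@H]1C=C(C)[C@H](COc2ccc3ccc(=O)oc3c2)[C@](C)(CCC(=O)OCC)C1 | intermediate
18 | trilithium salt of the ring-opened (Z)-2-oxidocinnamate carboxylate | [Li+].[Li+].[Li+].C=C(C)[C@@H]1C=C(C)[C@H](COc2ccc(/C=C\C(=O)[O-])c([O-])c2)[C@](C)(CCC(=O)[O-])C1 | intermediate (not isolated)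
19 | 3-[(1R,2R,5S)-1,3-dimethyl-2-{[(2-oxo-2H-chromen-7-yl)oxy]methyl}-5-(prop-1-en-2-yl)cyclohex-3-en-1-yl]propanoic acid | C=C(C)[C@@H]1C=C(C)[C@H](COc2ccc3ccc(=O)oc3c2)[C@](C)(CCC(=O)O)C1 | target

Total steps: 12. Longest linear sequence: 11 steps (steps 1–3 and 5–12, from 1 to 19); step 4 is a one-step branch.

Steps most likely to fail

Step 5. The doubly β-substituted enal may react too slowly, the diene may add 1,2 to the aldehyde instead, the enal may isomerise from Z to E before cycloaddition, or the catalyst may discriminate the enal faces poorly. The fallback gives up catalytic induction and resolves instead. It sets out from 6 and 8, which are combined under the achiral mixed Lewis acid AlBr3/AlMe3 (10:1) in toluene/CH2Cl2 to give the racemic adduct F1. NaBH4 in ethanol then gives the racemic alcohol F2. Lipase-catalysed acetylation with vinyl acetate (a lipase from a commercial panel, chosen for the required enantiopreference) should convert the unwanted (1S,5S,6R)-enantiomer into the acetate F3 and leave the unreacted alcohol, at which point the fallback comes back to the route at 10.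

Step 11. Ionisation must put palladium on the ring face that carries the aryloxymethyl arm, so it may be slow; the π-allyl complex may then lose a β-hydrogen to give a diene, or the alkenyl group may go to the wrong allyl terminus. The fallback replaces the boron cross-coupling by a stoichiometric organocopper substitution. It sets out from 14, which is phosphorylated with diethyl chlorophosphate and N-methylimidazole to the allylic diethyl phosphate F4. Treatment with the cuprate made from isopropenylmagnesium bromide and CuBr·SMe2 in THF at −78 to −30 °C should give anti substitution at the open allyl terminus, because the methyl-bearing terminus is fully substituted, and the fallback comes back to the route at 17.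

Step 8. The TBS enol ether may be desilylated to the saturated ketone instead of being dehydrogenated, or the new enone may lose the coumarin oxide by vinylogous β-elimination. The fallback replaces palladium dehydrosilylation by selenoxide elimination. It sets out from 12, which reacts regiospecifically with PhSeCl in CH2Cl2 at −78 °C to give the α-phenylselanyl ketone F5. Oxidation with H2O2/pyridine at 0 °C and syn-elimination of the selenoxide towards the methyl-bearing carbon should then give the enone, and the fallback comes back to the route at 13.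

Further compounds
F1 | step 5 | racemic ethyl 3-[(1R*,5S*,6S*)-3-(tert-butyldimethylsilyloxy)-6-formyl-1,5-dimethylcyclohex-3-en-1-yl]propanoate (1:1 mixture of 9 and its enantiomer) | CC(C)(C)[Si](C)(C)OC1=C[C@H](C)[C@H](C=O)[C@](C)(CCC(=O)OCC)C1.CC(C)(C)[Si](C)(C)OC1=C[C@@H](C)[C@@H](C=O)[C@@](C)(CCC(=O)OCC)C1
F2 | step 5 | racemic ethyl 3-[(1R*,5R*,6S*)-3-(tert-butyldimethylsilyloxy)-6-(hydroxymethyl)-1,5-dimethylcyclohex-3-en-1-yl]propanoate (1:1 mixture of 10 and its enantiomer) | CC(C)(C)[Si](C)(C)OC1=C[C@H](C)[C@H](CO)[C@](C)(CCC(=O)OCC)C1.CC(C)(C)[Si](C)(C)OC1=C[C@@H](C)[C@@H](CO)[C@@](C)(CCC(=O)OCC)C1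
F3 | step 5 | ethyl 3-[(1S,5S,6R)-6-(acetoxymethyl)-3-(tert-butyldimethylsilyloxy)-1,5-dimethylcyclohex-3-en-1-yl]propanoate | CC(C)(C)[Si](C)(C)OC1=C[C@@H](C)[C@@H](COC(C)=O)[C@@](C)(CCC(=O)OCC)C1
F4 | step 11 | ethyl 3-[(1R,2R,5R)-5-[(diethoxyphosphoryl)oxy]-1,3-dimethyl-2-{[(2-oxo-2H-chromen-7-yl)oxy]methyl}cyclohex-3-en-1-yl]propanoate | CCOP(=O)(OCC)O[C@H]1C=C(C)[C@H](COc2ccc3ccc(=O)oc3c2)[C@](C)(CCC(=O)OCC)C1
F5 | step 8 | ethyl 3-[1,3-dimethyl-5-oxo-2-{[(2-oxo-2H-chromen-7-yl)oxy]methyl}-4-(phenylselanyl)cyclohexyl]propanoate, selenium trans to the 3-methyl group | O=C1[C@@H]([Se]c2ccccc2)[C@H](C)[C@H](COc2ccc3ccc(=O)oc3c2)[C@](C)(CCC(=O)OCC)C1
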